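The readings come from a simulation for substances that don't exist, noise included.

A ratio of two readings, left-handed product over right-handed product, was what I wanted from the earlier runs, because the excess asked for follows from that ratio, which I call h.

| flask | left-handed substrate | right-handed substrate | solid reagent | remark | time |
|---|---|---|---|---|---|
| north-east | 0.30 M | 0.30 M | 2.5 equiv | run made earlier |  |
| north-west | 0.68 M | 0.68 M | 2.5 equiv | run made earlier |  |
| flask | 0.45 M | 0.45 M | 2.50 equiv |  | 40 h |

| run | time / h | left-handed product / % | right-handed product / % |
|---|---|---|---|
| north-east | 5.00 | 5.3 | 0.2 |
| north-east | 15.0 | 14.2 | 1.5 |
| north-east | 25.0 | 15.7 | 1.8 |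
| north-east | 40.0 | 16.3 | 2.1 |
| north-west | 5.00 | 3.8 | 0 |
| north-west | 15.0 | 11.6 | 1.9 |
| north-west | 25.0 | 15.5 | 1.2 |
| north-west | 40.0 | 16.2 | 2.0 |

(readings scatter by 0.5 percentage points)

- left-handed product and right-handed product together, in percent of the left-handed substrate and right-handed substrate charged together, at 40 h
- excess of left-handed product over right-handed product in the product at 40 h
- whether the exchange between left-handed substrate and right-handed substrate keeps pace with the reaction: how far the product's excess at 40 h gets from its value without exchange to its value with instant exchange (above 80% keeps pace, below 20% hardly takes part, else lags behind)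

- partner is single-handed; left-handed substrate and right-handed substrate are mirror images of each other, charged as a racemate, each of them at the stated concentration
- given per volume of solution although it is solid: solid reagent
- at the start none of the solid reagent is in solution
- an excess is below zero if the other one leads
- the handed part of partner does not stay in what it makes, so the products of the two hands are mirror images too

The bench rule reads h from the earliest sample, taking both substrates as still about equal. In the north-east run at 5.00 h this gave 26.5, but that right-handed product reading was 0.400 of the scatter of one reading, and the north-west run read 0%, which gives no ratio. The rule stopped there, whereas at 40.0 h the north-east reading stood at 4.20 times the scatter. So I pooled both runs and took L = 0.899, the common logarithm of pooled h, at 40.0 h, with a scatter of 0.0749. At 15.0 h, pooled L was 0.880.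

For the flask, which lies between the two runs in concentration, I kept L, which gives an excess of 77.6%. I took the mean final total, 18.3%, since the run totals differed by 0.2 percentage points. Unreplaced loss of the favoured substrate lowers L, but the change in pooled L between these samples, 0.0190, was less than the scatter of L at 40.0 h alone, so the readings could not tell a fall from no fall. I committed to "lags behind" as the middle verdict, a choice made without a measurement that supported it.

The forecast gave 18.3%, 77% and, differing from me, hardly takes part, in its words “I judge that exchange hardly takes part”.

The flask gave 18.4% and 78.2%, and its exchange lags behind, 64% of the way.

    solid reagent ⇌ partner, rate k1*(cs1 - [partner]) while solid is left; crystals form when [partner] > cs1 (solubility = 0.360 M, k = 0.280 h⁻¹)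
    partner + left-handed substrate → left-handed product (k = 0.210 M⁻¹ h⁻¹)
    partner ⇌ dormant form (K = 0.920, k = 0.0900 h⁻¹)
    partner + right-handed substrate → right-handed product (k = 0.0190 M⁻¹ h⁻¹)
    achiral form → waste (k = 0.650 h⁻¹)
    right-handed substrate ⇌ achiral form (K = 0.790, k = 0.130 h⁻¹)
    left-handed substrate ⇌ achiral form (K = 0.790, k = 0.130 h⁻¹)
    partner → decomposed reagent (k = 0.0350 h⁻¹)

Its product excess was 82.8% after 4.00 h. The selectivity factor of the two product-forming steps is 11.1, which is L = 1.04 for instant exchange. The flask ended lower, at L = 0.913. The neighbour flask with 0.620 equiv of solid reagent ended with an excess of 81.5%, at L = 0.992.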